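**Plan**
1. Retrosynthesis: the two phenolic O–benzyl bonds are cut first, the axial C4 carbinol goes back to a ketone and then to an exocyclic C4 methylene, and the tetrahydropyran is cut at O1–C2, C2–C3 and C5–C6.
2. Enabling feature: in the tetrahydropyran ring (O1, C2 aryl, C3, C4, C5, C6 arylethyl) C2 and C6 are both aldehyde-level carbinol carbons on O1. The C3–C4–C5 unit between them is functionalised on the central C4, so a 2-methylenepropane-1,3-diyl linchpin with a tin end and a silicon end fits between two aldehydes and leaves a carbon handle on C4.
3. Forward order: the arylpropanal and the stannane are joined first (C5–C6), the same flask then takes up O-benzylvanillin and closes the only new ring (O1–C2, C2–C3), and oxidative cleavage, hydride reduction and hydrogenolysis finish the target.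
4. Stereochemistry: C6 comes from the (R)-BINOL/Ti(OiPr)4 catalyst, C2 is relayed from C6 through a chair oxocarbenium closure (2,6-cis), and C4 comes from equatorial hydride delivery by LiBH(s-Bu)3 (axial hydroxyl).

Key step: step 4

Assumption: with the ring numbered O1, C2 (aryl), C3, C4 (carbinol), C5, C6 (arylethyl), the target is (2S,4S,6S), with the C2 and C6 substituents cis and the C4 hydroxyl axial, trans to both; compounds 1, 4 and 6 are taken as purchased.

**Step 1**
Reactants: 1 dihydroferulic acid, 3-(4-hydroxy-3-methoxyphenyl)propanoic acid
Product: 2 benzyl 3-(4-benzyloxy-3-methoxyphenyl)propanoate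
Conditions: BnBr (2.3 equiv), K2CO3 (3 equiv), DMF, 60 °C
Reagents that add atoms: benzyl bromide, BrCc1ccccc1
Why: Williamson ether synthesis and carboxylate O-alkylation run together, since K2CO3 deprotonates both the phenol and the acid and each anion displaces bromide from benzyl bromide (SN2), which protects the phenol and gives an ester ready for partial reduction.

**Step 2**
Reactants: 2 benzyl 3-(4-benzyloxy-3-methoxyphenyl)propanoate
Product: 3 3-(4-benzyloxy-3-methoxyphenyl)propanal
Conditions: (i-Bu)2AlH (1.1 equiv), CH2Cl2, −78 °C; MeOH, then aq potassium sodium tartrate (KNaC4H4O6)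
Reagents that add atoms: none
Why: Partial ester reduction with diisobutylaluminium hydride, in which one hydride adds at −78 °C to give an aluminium hemiacetal that should persist until the quench and then release the aldehyde, while the aryl benzyl ether is inert.

**Step 3**
Reactants: 4 2-(chloromethyl)-3-(trimethylsilyl)prop-1-ene
Product: 5 tributyl{2-[(trimethylsilyl)methyl]allyl}stannane
Conditions: Bu3SnH, LiN(i-Pr)2, THF, 0 °C; then 4, −78 °C to rt
Reagents that add atoms: tributyltin hydride, CCCC[SnH](CCCC)CCCC (used as tributylstannyllithium)
Why: Nucleophilic substitution of the allylic chloride by Bu3SnLi, in which the direct and the allylically transposed displacement give the same constitution and the less reactive C–Si bond is left untouched.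

**Step 4**
Reactants: 3 3-(4-benzyloxy-3-methoxyphenyl)propanal; 5 tributyl{2-[(trimethylsilyl)methyl]allyl}stannane; 6 O-benzylvanillin, 4-benzyloxy-3-methoxybenzaldehyde
Product: 9 (2S,6S)-2-(4-benzyloxy-3-methoxyphenyl)-6-[2-(4-benzyloxy-3-methoxyphenyl)ethyl]-4-methylenetetrahydro-2H-pyran, via stannyl ether 7 (not isolated), via silyl ether 8 (not isolated)
Conditions: (R)-BINOL (20 mol%), Ti(OiPr)4 (10 mol%), 4 Å MS, CH2Cl2, −20 °C, 3 + 5 (1.05 equiv); then 6 (1.3 equiv), Me3SiOTf (2 equiv), Et2O, −78 °C; Et3N, then aq KF
Reagents that add atoms: none
Why: The (R)-BINOL/Ti(OiPr)4 Lewis acid activates aldehyde 3 and the allylstannane terminus of 5 adds with allylic transposition (Keck asymmetric allylation) to give the (S)-configured stannyl ether 7, which Me3SiOTf converts into silyl ether 8; 8 and aldehyde 6 then condense under Me3SiOTf to an (E)-oxocarbenium ion that the pendant allylsilane attacks with loss of the silyl group, so that C5–C6, O1–C2 and C2–C3 are all formed in one flask. The closest known reaction type is the two-stage pyran annulation in which a catalytic asymmetric allylstannation is followed by a silyl-triflate-promoted intramolecular Sakurai (silyl-Prins) cyclisation, both stages being established for this bifunctional reagent, so that only the omitted isolation of the intermediate alcohol is an operational change. The tetrahydropyran closes in a 6-endo-trig mode through a chair transition state. C6 is set by the catalyst, since the (R)-BINOL complex delivers the allyl group to the Re face of the aliphatic aldehyde and this face gives the S configuration, and C2 is set by C6, since the (E)-oxocarbenium substituent and the arylethyl group both lie equatorial in the chair, which makes the ring 2,6-cis. The step needs chemoselectivity between the two allylmetal termini, which the far higher nucleophilicity of the allylstannane under the mild Lewis acid secures, and it needs the closure to outrun oxonia-Cope exchange and ionisation of the electron-rich benzylic ether, which the fast allylsilane terminator, the temperature of −78 °C and the choice of the aliphatic aldehyde for the first stage (no benzylic carbinol enters the acid stage) secure.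

**Step 5**
Reactants: 9 (2S,6S)-2-(4-benzyloxy-3-methoxyphenyl)-6-[2-(4-benzyloxy-3-methoxyphenyl)ethyl]-4-methylenetetrahydro-2H-pyran
Product: 10 (2S,6S)-2-(4-benzyloxy-3-methoxyphenyl)-6-[2-(4-benzyloxy-3-methoxyphenyl)ethyl]tetrahydro-4H-pyran-4-one
Conditions: OsO4 (2 mol%), NaIO4 (4 equiv), 2,6-lutidine, dioxane/H2O (3:1), rt
Reagents that add atoms: osmium tetroxide, O=[Os](=O)(=O)=O (transfers the ketone oxygen; kept in turnover by sodium periodate, [Na+].[O-][I](=O)(=O)=O)
Why: Lemieux–Johnson oxidation, in which OsO4 dihydroxylates the 1,1-disubstituted exocyclic alkene and NaIO4 cleaves the diol to the ketone and formaldehyde and regenerates OsO4, while 2,6-lutidine suppresses over-oxidation and the arenes, benzyl ethers and both ring stereocentres are not touched.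

**Step 6**
Reactants: 10 (2S,6S)-2-(4-benzyloxy-3-methoxyphenyl)-6-[2-(4-benzyloxy-3-methoxyphenyl)ethyl]tetrahydro-4H-pyran-4-one
Product: 11 (2S,4S,6S)-2-(4-benzyloxy-3-methoxyphenyl)-6-[2-(4-benzyloxy-3-methoxyphenyl)ethyl]tetrahydro-2H-pyran-4-ol
Conditions: LiBH(s-Bu)3 (1.3 equiv), THF, −78 °C; then aq NaOH, H2O2, 0 °C
Reagents that add atoms: none
Why: Diastereoselective ketone reduction with a bulky trialkylborohydride, which in the chair that keeps the C2 and C6 substituents equatorial approaches along the equatorial trajectory, so that the new C4 hydroxyl is axial (4S), trans to both ring substituents, while the oxidative work-up only removes the borane.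

**Step 7**
Reactants: 11 (2S,4S,6S)-2-(4-benzyloxy-3-methoxyphenyl)-6-[2-(4-benzyloxy-3-methoxyphenyl)ethyl]tetrahydro-2H-pyran-4-ol
Product: 12 (2S,4S,6S)-2-(4-hydroxy-3-methoxyphenyl)-6-[2-(4-hydroxy-3-methoxyphenyl)ethyl]tetrahydro-2H-pyran-4-ol
Conditions: H2 (1 atm), Pd/C (10% Pd on carbon), EtOAc, rt
Reagents that add atoms: none
Why: Catalytic hydrogenolysis over Pd/C cleaves the two aryl benzyl ethers, whose phenoxide leaving groups make them react far faster than the secondary, electron-rich benzylic C2–O1 bond of the ring, so that hydrogen uptake is stopped at two equivalents and the three stereocentres remain as set.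

**Compound list**
1 | dihydroferulic acid, 3-(4-hydroxy-3-methoxyphenyl)propanoic acid | COc1cc(CCC(=O)O)ccc1O | starting material
2 | benzyl 3-(4-benzyloxy-3-methoxyphenyl)propanoate | COc1cc(CCC(=O)OCc2ccccc2)ccc1OCc1ccccc1 | intermediate
3 | 3-(4-benzyloxy-3-methoxyphenyl)propanal | COc1cc(CCC=O)ccc1OCc1ccccc1 | intermediate
4 | 2-(chloromethyl)-3-(trimethylsilyl)prop-1-ene | C=C(CCl)C[Si](C)(C)C | starting material
5 | tributyl{2-[(trimethylsilyl)methyl]allyl}stannane | C=C(C[Si](C)(C)C)C[Sn](CCCC)(CCCC)CCCC | intermediate
6 | O-benzylvanillin, 4-benzyloxy-3-methoxybenzaldehyde | COc1cc(C=O)ccc1OCc1ccccc1 | starting material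
7 | tributylstannyl ether of (3S)-1-(4-benzyloxy-3-methoxyphenyl)-5-[(trimethylsilyl)methyl]hex-5-en-3-ol | COc1cc(CC[C@H](O[Sn](CCCC)(CCCC)CCCC)CC(=C)C[Si](C)(C)C)ccc1OCc1ccccc1 | intermediate (not isolated)
8 | trimethylsilyl ether of (3S)-1-(4-benzyloxy-3-methoxyphenyl)-5-[(trimethylsilyl)methyl]hex-5-en-3-ol | COc1cc(CC[C@H](O[Si](C)(C)C)CC(=C)C[Si](C)(C)C)ccc1OCc1ccccc1 | intermediate (not isolated)
9 | (2S,6S)-2-(4-benzyloxy-3-methoxyphenyl)-6-[2-(4-benzyloxy-3-methoxyphenyl)ethyl]-4-methylenetetrahydro-2H-pyran (2,6-cis) | COc1cc(CC[C@H]2CC(=C)C[C@@H](c3ccc(OCc4ccccc4)c(OC)c3)O2)ccc1OCc1ccccc1 | intermediate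
10 | (2S,6S)-2-(4-benzyloxy-3-methoxyphenyl)-6-[2-(4-benzyloxy-3-methoxyphenyl)ethyl]tetrahydro-4H-pyran-4-one | COc1cc(CC[C@H]2CC(=O)C[C@@H](c3ccc(OCc4ccccc4)c(OC)c3)O2)ccc1OCc1ccccc1 | intermediate
11 | (2S,4S,6S)-2-(4-benzyloxy-3-methoxyphenyl)-6-[2-(4-benzyloxy-3-methoxyphenyl)ethyl]tetrahydro-2H-pyran-4-ol (4-OH axial) | COc1cc(CC[C@H]2C[C@H](O)C[C@@H](c3ccc(OCc4ccccc4)c(OC)c3)O2)ccc1OCc1ccccc1 | intermediate
12 | (2S,4S,6S)-2-(4-hydroxy-3-methoxyphenyl)-6-[2-(4-hydroxy-3-methoxyphenyl)ethyl]tetrahydro-2H-pyran-4-ol | COc1cc(CC[C@H]2C[C@H](O)C[C@@H](c3ccc(O)c(OC)c3)O2)ccc1O | target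

**Totals**
Total step count: 7. Longest linear sequence: 6 steps (steps 1, 2, 4, 5, 6 and 7, from compound 1).

**Steps most likely to fail**

First, step 4. Three processes threaten the one-flask form:
- Incomplete consumption of 3 or 5 in the first stage would carry a second aliphatic aldehyde or a free allylstannane into the acid stage and lead to wrongly paired pyrans.
- The isopropanol and BINOL released by the catalyst are silylated as well and can divert aldehyde 6 into open-chain acetals and intermolecular allylation.
- Enantiomeric or cis/trans purity may be lost through oxonia-Cope exchange or ionisation of the electron-rich benzylic C2–O1 bond if the mixture warms before the quench.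

The fallback sets out from 3 and 5 and returns at 9; it divides the annulation into its two separately established halves. The allylation is run alone with the same catalyst, and aqueous KF work-up and chromatography should give the free alcohol (3S)-1-(4-benzyloxy-3-methoxyphenyl)-5-[(trimethylsilyl)methyl]hex-5-en-3-ol F1. At this point it is free of titanium, BINOL, isopropanol and tin, and its enantiomeric purity can be checked. F1 and 6 are then combined with Me3SiOTf in Et2O at −78 °C, the two-component silyl-Prins closure, which rejoins the route at 9.

Second, step 7. Hydrogenolysis may run on past the two aryl benzyl ethers and cleave the benzylic C2–O1 bond of the ring, which opens the tetrahydropyran and destroys C2. The fallback sets out from 11 and returns at 12. The benzyl groups are removed by single-electron transfer in place of surface hydrogenolysis, with lithium 4,4′-di-tert-butylbiphenylide in THF at −78 °C followed by aqueous NH4Cl. Each aryl benzyl ether should fragment to a phenoxide and a benzyl anion that is protonated to toluene on work-up. Once the phenoxide has formed, the ring on C2 is too electron-rich to accept an electron, and the ring ether would have to expel an alkoxide, so the tetrahydropyran should stay closed. This fallback passes through no new isolable compound (F0).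

Third, step 2. The aluminium hemiacetal may collapse before the quench, and the aldehyde set free is then reduced further, which leaves a mixture of ester, aldehyde and primary alcohol. The fallback sets out from 2 and returns at 3. The ester is reduced completely with LiAlH4 in THF at 0 °C to 3-(4-benzyloxy-3-methoxyphenyl)propan-1-ol F2, and a Swern oxidation ((COCl)2, DMSO, Et3N, CH2Cl2, −78 °C) then gives 3.

**Further compounds**
F1 | step 4 | (3S)-1-(4-benzyloxy-3-methoxyphenyl)-5-[(trimethylsilyl)methyl]hex-5-en-3-ol | COc1cc(CC[C@H](O)CC(=C)C[Si](C)(C)C)ccc1OCc1ccccc1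
F0 | step 7 | none | none
F2 | step 2 | 3-(4-benzyloxy-3-methoxyphenyl)propan-1-ol | COc1cc(CCCO)ccc1OCc1ccccc1
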